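(The data were generated by integration from invented constants, noise included.)

The flask held 0.20 M of starting material against 0.300 M of partner, more partner than starting material, yet the mono adducts of the earlier runs stood far short of what their charges allow.

| flask | starting material | partner | remark | time |
|---|---|---|---|---|
| violet | 0.20 M | 0.42 M | run made earlier |  |
| green | 0.20 M | 0.66 M | run made earlier |  |
| red | 0.30 M | 0.30 M | run made earlier |  |
| flask | 0.20 M | 0.300 M |  | 20 h |

| run | time / h | first product / % | other mono adduct / % |
|---|---|---|---|
| violet | 1.50 | 17.0 | 21.9 |
| violet | 3.00 | 17.0 | 24.0 |
| violet | 6.00 | 16.7 | 23.4 |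
| violet | 10.0 | 16.3 | 25.8 |
| violet | 20.0 | 15.0 | 22.4 |
| green | 1.50 | 15.3 | 32.5 |
| green | 3.00 | 14.6 | 32.5 |
| green | 6.00 | 16.3 | 29.4 |
| green | 10.0 | 16.2 | 31.0 |
| green | 20.0 | 14.4 | 31.7 |
| red | 4.00 | 14.6 | 14.5 |
| red | 8.00 | 14.0 | 17.2 |
| red | 12.0 | 16.5 | 17.0 |
| red | 15.0 | 14.4 | 16.8 |
| red | 20.0 | 13.2 | 16.9 |

(each reading ± 1 percentage point)

- what was read earlier has a scatter of 1 percentage point, one standard deviation
- the reaction counts as stopped when no species that holds the starting material changes by six tenths of a point or more over the second half of the time

- the state of affairs at 20 h: stopped, and by what, or still going (the partner has run out first / forward and back rates have come level / all of the starting material has reacted / it is still moving)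
- how much first product there is at 20 h, in percent of the starting material charged
- how much other mono adduct there is at 20 h, in percent of the starting material charged

I averaged the plateaus of other mono adduct: 23.5 % in violet, 31.4 % in green, and 17.0 % in red without its first reading. Violet paid 8.94 moles of partner charged per mole of other mono adduct found, and this partner price was higher in green at 10.5, with more partner, and lower in red at 5.89, with more starting material and less partner.

I took two extremes for the flask as my estimate. At violet's price, which the flask should undercut with less partner, its charge buys 16.8 %. At red's price, which it should exceed with less starting material, it buys 25.5 %. The line through violet and green rises 6.53 M⁻¹, which put the flask's price at 8.15 and its other mono adduct at 18.4 %. The last first-product readings averaged 14.2 %, and I committed to that, with partner ending the reaction.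

The forecast gave the partner has run out first, 15.8 % and 19.5 %, from “a kinetic freeze when partner is exhausted”, and my other mono adduct stood lower. The flask gave the partner has run out first, 14.9 % and 18.1 %, a price of 8.29.

    starting material + partner → first product + by-product (k = 8.40 × 10⁻⁴ M⁻¹ s⁻¹)
    starting material + partner → other mono adduct + by-product (k = 6.90 × 10⁻⁴ M⁻¹ s⁻¹)
    partner + first product → double product + by-product (k = 0.00150 M⁻¹ s⁻¹)
    partner + other mono adduct → double product + by-product (k = 1.30 × 10⁻⁵ M⁻¹ s⁻¹)
    partner + first product → over-reaction product (k = 7.90 × 10⁻⁴ M⁻¹ s⁻¹)
    partner → decomposed reagent (k = 6.10 × 10⁻⁴ s⁻¹)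

At the flask's charged amounts, partner decomposed 1.99 times as fast as starting material took it. After 20.0 h the flask held 0.205 M of decomposed reagent, with 0 % of partner and 60 % of starting material left, so partner was the limiting reagent. For 0.75 M of partner on 0.20 M of starting material, the line from violet's 8.94 gives a price of 11.1, hence 33.8 % other mono adduct; the computed neighbour flask gave 33.4 %.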